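**Plan**

1. Dioxolane numbering used here: O1–O2–C3(CH3)(CH2CO2H)–C4H2–C5(CH3)(C16 chain). The retrosynthesis cuts C9=C10 of the side chain (HWE), then ring bond O1–C5 (closure onto a C5=CH2 group), then O2–C3 (perhydrolysis of an oxetane), then the C–C bonds around a 2-methylenepropane-1,3-diyl unit.
2. Forward: C15 skipped enyne → E-allylic alcohol → epoxide → 1,3-diol → oxetane → C3 hydroperoxide → 1,2-dioxolane (the only ring, closed in step 9) → acetic acid arm → ozonolysis → triene by HWE.
3. Stereochemistry: C3 comes from a Sharpless epoxidation, is carried through the oxetane and is inverted once by H2O2. C5 comes from catalyst-controlled proton and oxygen delivery in the ring closure. 11E,13E come with the dienal; 9E comes from the HWE.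
4. Enabling feature: ring atom C5 bears a CH3 group and lies three atoms from the free peroxide oxygen (O–O–C3–C4–C5). Both the O1–C5 bond and that CH3 can therefore arise from an exocyclic C5=CH2 by Markovnikov 5-exo addition of the C3–OOH group.

Key step: step 9

Remark: the sense of induction of the chiral acid in step 9 cannot be predicted for a hydroperoxide nucleophile, so both catalyst enantiomers would be tried and the one that gives the (5R) centre used; catalysts are not counted as starting materials.

Remark: magnesium (step 1), n-butyllithium (step 3) and p-toluenesulfonyl chloride (step 6) are listed as atom-adding reagents because their atoms enter the not-isolated intermediates 3, 7 and 11; these atoms leave again within the same step and are absent from the isolated products 4, 8 and 12.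

**Route**

Step 1
Reactants: 1 9-bromonon-1-ene; 2 3-chloro-2-(chloromethyl)prop-1-ene
Product: 4 2-(chloromethyl)dodeca-1,11-diene, via non-8-en-1-ylmagnesium bromide 3 (not isolated)
Conditions: Mg, THF; then added to 2 (3 equiv), CuI (5 mol %), THF, −20 °C → rt
Reagents that add atoms: magnesium ([Mg])
Why: Copper-catalysed coupling of a primary alkyl Grignard reagent with an allylic chloride; SN2 and SN2′ give the same product because 2 is symmetric, and the excess of 2 should keep the second chloride unreacted.

Step 2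
Reactants: 4 2-(chloromethyl)dodeca-1,11-diene
Product: 5 4-methylidenetetradec-13-en-1-yne
Conditions: HC≡CMgBr (2 equiv), CuBr·SMe2 (10 mol %), THF, 50 °C
Reagents that add atoms: ethynylmagnesium bromide (C#C[Mg]Br)
Why: Copper-catalysed allyl–alkynyl coupling of an alkynyl Grignard reagent with a primary allylic chloride should give the skipped enyne, again with one constitution from either SN2 or SN2′ attack.

Step 3
Reactants: 5 4-methylidenetetradec-13-en-1-yne
Product: 8 (2E)-3-methyl-5-methylidenepentadeca-2,14-dien-1-ol, via dimethyl[(1E)-2-methyl-4-methylidenetetradeca-1,13-dien-1-yl]alumane 6 (not isolated), via lithium butyl(dimethyl)[(1E)-2-methyl-4-methylidenetetradeca-1,13-dien-1-yl]aluminate 7 (not isolated)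
Conditions: Me3Al, Cp2ZrCl2 (25 mol %), CH2Cl2, 0 °C → rt; volatiles removed; n-BuLi, THF/hexane, −30 °C; (CH2O)n, rt; aqueous work-up
Reagents that add atoms: trimethylaluminium (C[Al](C)C); formaldehyde (C=O); n-butyllithium ([Li]CCCC)
Why: Zirconium-catalysed syn-carboalumination of the terminal alkyne puts CH3 on the internal and Al on the terminal carbon on the same side, and the alanate is hydroxymethylated with retention, which fixes the 2E geometry; the 1,1-disubstituted and monosubstituted alkenes should react far more slowly than the alkyne.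

Step 4
Reactants: 8 (2E)-3-methyl-5-methylidenepentadeca-2,14-dien-1-ol
Product: 9 [(2S,3S)-3-methyl-3-(2-methylidenedodec-11-en-1-yl)oxiran-2-yl]methanol
Conditions: Ti(OiPr)4 (10 mol %), L-(+)-diethyl tartrate (12 mol %), t-BuOOH, 4 Å MS, CH2Cl2, −20 °C
Reagents that add atoms: tert-butyl hydroperoxide (CC(C)(C)OO)
Why: Sharpless asymmetric epoxidation of an E-trisubstituted allylic alcohol; L-(+)-tartrate should deliver oxygen to the face that gives the (2S,3S)-epoxide (the geraniol pattern), which sets the future C3 centre, and the non-allylic alkenes are not epoxidised.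

Step 5
Reactants: 9 [(2S,3S)-3-methyl-3-(2-methylidenedodec-11-en-1-yl)oxiran-2-yl]methanol
Product: 10 (3S)-3-methyl-5-methylidenepentadec-14-ene-1,3-diol
Conditions: Red-Al (2 equiv), THF, 0 °C → rt
Reagents that add atoms: none
Why: Hydroxyl-directed hydride delivery from the alkoxyaluminium hydride to C2 of the 2,3-epoxy alcohol opens the C2–O bond and should give the 1,3-diol with the tertiary carbinol centre untouched.

Step 6
Reactants: 10 (3S)-3-methyl-5-methylidenepentadec-14-ene-1,3-diol
Product: 12 (2S)-2-methyl-2-(2-methylidenedodec-11-en-1-yl)oxetane, via (3S)-3-hydroxy-3-methyl-5-methylidenepentadec-14-en-1-yl 4-methylbenzenesulfonate 11 (not isolated)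
Conditions: n-BuLi (1.0 equiv), THF, 0 °C; TsCl (1.0 equiv); n-BuLi (1.1 equiv), 0 → 60 °C
Reagents that add atoms: p-toluenesulfonyl chloride (Cc1ccc(cc1)S(Cl)(=O)=O)
Why: Selective sulfonylation of the primary alkoxide followed by 4-exo-tet Williamson closure by the tertiary alkoxide should give the oxetane with retention, because only the O–H bond of the stereocentre reacts.

Step 7
Reactants: 12 (2S)-2-methyl-2-(2-methylidenedodec-11-en-1-yl)oxetane
Product: 13 (3R)-3-hydroperoxy-3-methyl-5-methylidenepentadec-14-en-1-ol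
Conditions: anhydrous H2O2 in Et2O (excess), TMSOTf (cat.), Et2O, −78 → 0 °C
Reagents that add atoms: hydrogen peroxide (OO)
Why: Lewis-acid-promoted perhydrolysis of a 2,2-disubstituted oxetane, in which H2O2 attacks the more substituted ring carbon with inversion, should give the tertiary (R)-hydroperoxide and free the primary alcohol; low temperature and the ether solvent are meant to hold back protonation of the alkene.

Step 8
Reactants: 13 (3R)-3-hydroperoxy-3-methyl-5-methylidenepentadec-14-en-1-ol
Product: 14 (3R)-3-hydroperoxy-3-methyl-5-methylidenepentadec-14-en-1-yl acetate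
Conditions: immobilised Candida antarctica lipase B, vinyl acetate, MTBE, rt
Reagents that add atoms: vinyl acetate (C=COC(C)=O)
Why: Lipase-catalysed transesterification should acylate the unhindered primary hydroxyl and leave the tertiary hydroperoxide untouched, which removes the competing oxygen nucleophile before the acid-catalysed ring closure.

Step 9
Reactants: 14 (3R)-3-hydroperoxy-3-methyl-5-methylidenepentadec-14-en-1-yl acetate
Product: 15 2-[(3S,5R)-5-(dec-9-en-1-yl)-3,5-dimethyl-1,2-dioxolan-3-yl]ethyl acetate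
Conditions: chiral imidodiphosphorimidate (IDPi) Brønsted acid (5 mol %), cyclohexane, 30–40 °C, dark
Reagents that add atoms: none
Why: Proposed new method: the confined, strongly acidic chiral imidodiphosphorimidate is expected to protonate the terminal CH2 of the 1,1-disubstituted alkene in concert with attack of the hydrogen-bonded hydroperoxide oxygen on the developing tertiary cation at C5, so that the O1–C5 bond and the C5 methyl group arise together in one 5-exo-trig closure (O–O–C3–C4–C5) that forms the 1,2-dioxolane. The closest known reaction types are the chiral-acid-catalysed intramolecular hydroalkoxylation of unactivated 1,1-disubstituted alkenes to 2,2-disubstituted tetrahydrofurans and the classical acid-catalysed Markovnikov addition of hydroperoxides to such alkenes. The new C5 centre should be set by the catalyst, because the resident C3 centre carries two groups of similar size (CH3 and CH2CH2OAc) and exerts almost no bias; the catalyst enantiomer is chosen for the (5R) face, which places the two methyl groups cis. C3 is not touched and keeps the configuration from step 7. The step needs face selectivity at C5 and chemoselectivity for the 1,1-disubstituted alkene; the monosubstituted C=C bond cannot give a tertiary cation, and the acetate has removed the primary hydroxyl that could otherwise close a six-membered ether. Alkene isomers formed by reversible protonation return to the same C5 cation and should converge on the same product.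

Step 10
Reactants: 15 2-[(3S,5R)-5-(dec-9-en-1-yl)-3,5-dimethyl-1,2-dioxolan-3-yl]ethyl acetate
Product: 16 2-[(3S,5R)-5-(dec-9-en-1-yl)-3,5-dimethyl-1,2-dioxolan-3-yl]ethan-1-ol
Conditions: K2CO3 (cat.), MeOH, 0 °C → rt
Reagents that add atoms: none
Why: Base-catalysed methanolysis of the acetate; both oxygen-bearing ring carbons are fully substituted and no carbonyl is β to the peroxide at this stage, so base-induced fragmentation of the dioxolane is not available.

Step 11
Reactants: 16 2-[(3S,5R)-5-(dec-9-en-1-yl)-3,5-dimethyl-1,2-dioxolan-3-yl]ethan-1-ol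
Product: 18 2-[(3R,5R)-5-(dec-9-en-1-yl)-3,5-dimethyl-1,2-dioxolan-3-yl]acetic acid, via 2-[(3R,5R)-5-(dec-9-en-1-yl)-3,5-dimethyl-1,2-dioxolan-3-yl]acetaldehyde 17 (not isolated)
Conditions: TEMPO (20 mol %), PhI(OAc)2 (2.5 equiv), MeCN/H2O 1:1, rt
Reagents that add atoms: water (O)
Why: Oxoammonium-catalysed oxidation should take the primary alcohol through the aldehyde hydrate to the acid under near-neutral conditions that spare the peroxide and the terminal alkene (the change of C3 descriptor from S to R is a change of CIP priority only).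

Step 12
Reactants: 18 2-[(3R,5R)-5-(dec-9-en-1-yl)-3,5-dimethyl-1,2-dioxolan-3-yl]acetic acid
Product: 20 2-[(3R,5R)-3,5-dimethyl-5-(9-oxononyl)-1,2-dioxolan-3-yl]acetic acid, via 2-[(3R,5R)-3,5-dimethyl-5-[8-(1,2,4-trioxolan-3-yl)octyl]-1,2-dioxolan-3-yl]acetic acid 19 (not isolated)
Conditions: O3, CH2Cl2, −78 °C; then Me2S, −78 °C → rt
Reagents that add atoms: ozone ([O-][O+]=O)
Why: Ozonolysis of the only remaining C=C bond with reductive work-up; hindered dialkyl peroxides are inert to ozone and to dimethyl sulfide, which should reduce only the ozonide.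

Step 13
Reactants: 21 (2E,4E)-hepta-2,4-dienal
Product: 22 (2E,4E)-hepta-2,4-dien-1-ol
Conditions: NaBH4, CeCl3·7H2O, MeOH, 0 °C
Reagents that add atoms: none
Why: Luche 1,2-reduction of the dienal, which leaves the E,E geometry untouched.

Step 14
Reactants: 22 (2E,4E)-hepta-2,4-dien-1-ol
Product: 23 (2E,4E)-1-bromohepta-2,4-diene
Conditions: PBr3 (0.4 equiv), Et2O, −10 °C, dark; used crude
Reagents that add atoms: phosphorus tribromide (BrP(Br)Br)
Why: SN2 bromination of the primary dienylic alcohol at low temperature, with the bromide used at once to limit allylic transposition and E/Z leakage.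

Step 15
Reactants: 23 (2E,4E)-1-bromohepta-2,4-diene
Product: 24 diethyl [(2E,4E)-hepta-2,4-dien-1-yl]phosphonate
Conditions: P(OEt)3 (neat), 100–120 °C
Reagents that add atoms: triethyl phosphite (CCOP(OCC)OCC)
Why: Michaelis–Arbuzov reaction of a primary allylic bromide with triethyl phosphite.

Step 16
Reactants: 20 2-[(3R,5R)-3,5-dimethyl-5-(9-oxononyl)-1,2-dioxolan-3-yl]acetic acid; 24 diethyl [(2E,4E)-hepta-2,4-dien-1-yl]phosphonate
Product: 25 2-[(3R,5R)-5-[(9E,11E,13E)-hexadeca-9,11,13-trien-1-yl]-3,5-dimethyl-1,2-dioxolan-3-yl]acetic acid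
Conditions: 24, LiHMDS, THF/DMPU, −78 °C; then 20 pre-treated with LiHMDS (1.0 equiv, THF, −78 °C); → rt; 1 M HCl work-up
Reagents that add atoms: none
Why: Horner–Wadsworth–Emmons olefination of the aliphatic aldehyde at the α-carbon of the allylic phosphonate anion should form C9=C10 with E selectivity and complete the all-E triene; the acid is carried as its lithium carboxylate, so no enolisable carbonyl is β to the peroxide and retro-oxa-Michael ring opening is blocked.

**Compound list**

1 | 9-bromonon-1-ene | C=CCCCCCCCBr | starting material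
2 | 3-chloro-2-(chloromethyl)prop-1-ene | C=C(CCl)CCl | starting material
3 | non-8-en-1-ylmagnesium bromide | C=CCCCCCCC[Mg]Br | intermediate
4 | 2-(chloromethyl)dodeca-1,11-diene | C=CCCCCCCCCC(=C)CCl | intermediate
5 | 4-methylidenetetradec-13-en-1-yne | C=CCCCCCCCCC(=C)CC#C | intermediate
6 | dimethyl[(1E)-2-methyl-4-methylidenetetradeca-1,13-dien-1-yl]alumane | C=CCCCCCCCCC(=C)C/C(C)=C/[Al](C)C | intermediate
7 | lithium butyl(dimethyl)[(1E)-2-methyl-4-methylidenetetradeca-1,13-dien-1-yl]aluminate | C=CCCCCCCCCC(=C)C/C(C)=C/[Al-](C)(C)CCCC.[Li+] | intermediate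
8 | (2E)-3-methyl-5-methylidenepentadeca-2,14-dien-1-ol | C=CCCCCCCCCC(=C)C/C(C)=C/CO | intermediate
9 | [(2S,3S)-3-methyl-3-(2-methylidenedodec-11-en-1-yl)oxiran-2-yl]methanol | C=CCCCCCCCCC(=C)C[C@@]1(C)[C@H](CO)O1 | intermediate
10 | (3S)-3-methyl-5-methylidenepentadec-14-ene-1,3-diol | C=CCCCCCCCCC(=C)C[C@@](O)(C)CCO | intermediate
11 | (3S)-3-hydroxy-3-methyl-5-methylidenepentadec-14-en-1-yl 4-methylbenzenesulfonate | C=CCCCCCCCCC(=C)C[C@@](O)(C)CCOS(=O)(=O)c1ccc(C)cc1 | intermediate
12 | (2S)-2-methyl-2-(2-methylidenedodec-11-en-1-yl)oxetane | C=CCCCCCCCCC(=C)C[C@@]1(C)CCO1 | intermediate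
13 | (3R)-3-hydroperoxy-3-methyl-5-methylidenepentadec-14-en-1-ol | C=CCCCCCCCCC(=C)C[C@](C)(CCO)OO | intermediate
14 | (3R)-3-hydroperoxy-3-methyl-5-methylidenepentadec-14-en-1-yl acetate | C=CCCCCCCCCC(=C)C[C@](C)(CCOC(C)=O)OO | intermediate
15 | 2-[(3S,5R)-5-(dec-9-en-1-yl)-3,5-dimethyl-1,2-dioxolan-3-yl]ethyl acetate | C=CCCCCCCCC[C@]1(C)C[C@](C)(CCOC(C)=O)OO1 | intermediate
16 | 2-[(3S,5R)-5-(dec-9-en-1-yl)-3,5-dimethyl-1,2-dioxolan-3-yl]ethan-1-ol | C=CCCCCCCCC[C@]1(C)C[C@](C)(CCO)OO1 | intermediate
17 | 2-[(3R,5R)-5-(dec-9-en-1-yl)-3,5-dimethyl-1,2-dioxolan-3-yl]acetaldehyde | C=CCCCCCCCC[C@]1(C)C[C@](C)(CC=O)OO1 | intermediate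
18 | 2-[(3R,5R)-5-(dec-9-en-1-yl)-3,5-dimethyl-1,2-dioxolan-3-yl]acetic acid | C=CCCCCCCCC[C@]1(C)C[C@](C)(CC(=O)O)OO1 | intermediate
19 | 2-[(3R,5R)-3,5-dimethyl-5-[8-(1,2,4-trioxolan-3-yl)octyl]-1,2-dioxolan-3-yl]acetic acid (both epimers at the trioxolane carbon) | O1COOC1CCCCCCCC[C@]1(C)C[C@](C)(CC(=O)O)OO1 | intermediate
20 | 2-[(3R,5R)-3,5-dimethyl-5-(9-oxononyl)-1,2-dioxolan-3-yl]acetic acid | O=CCCCCCCCC[C@]1(C)C[C@](C)(CC(=O)O)OO1 | intermediate
21 | (2E,4E)-hepta-2,4-dienal | CC/C=C/C=C/C=O | starting material
22 | (2E,4E)-hepta-2,4-dien-1-ol | CC/C=C/C=C/CO | intermediate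
23 | (2E,4E)-1-bromohepta-2,4-diene | CC/C=C/C=C/CBr | intermediate
24 | diethyl [(2E,4E)-hepta-2,4-dien-1-yl]phosphonate | CC/C=C/C=C/CP(=O)(OCC)OCC | intermediate
25 | 2-[(3R,5R)-5-[(9E,11E,13E)-hexadeca-9,11,13-trien-1-yl]-3,5-dimethyl-1,2-dioxolan-3-yl]acetic acid | CC/C=C/C=C/C=C/CCCCCCCC[C@]1(C)C[C@](C)(CC(=O)O)OO1 | target

**Step count and risks**

Total step count: 16. Longest linear sequence: 13 (steps 1–12 and 16); the phosphonate branch (steps 13–15) joins in step 16.

Steps most likely to fail:

1. Step 9 (Proposed new method). The catalyst may not control the face of C–O bond formation well enough, so that both C5 epimers form. The strong acid may also ionise or rearrange the tertiary hydroperoxide before the alkene is protonated. The fallback uses known electrophile-mediated peroxide cyclisation and gives up reagent control in favour of separation. It sets out from 14. Intramolecular peroxymercuration (Hg(OAc)2, 1 equiv, CH2Cl2, 0 °C) should engage the 1,1-disubstituted alkene first, because the hydroperoxide is tethered to it. This would give 2-[(3S,5R)-5-[(acetyloxymercurio)methyl]-5-(dec-9-en-1-yl)-3-methyl-1,2-dioxolan-3-yl]ethyl acetate F1 together with 2-[(3S,5S)-5-[(acetyloxymercurio)methyl]-5-(dec-9-en-1-yl)-3-methyl-1,2-dioxolan-3-yl]ethyl acetate F2. Reductive demercuration (NaBH4, aqueous NaOH, 0 °C) would then give 15 and 2-[(3S,5S)-5-(dec-9-en-1-yl)-3,5-dimethyl-1,2-dioxolan-3-yl]ethyl acetate F3, which are separated by chromatography. The fallback comes back to the route at 15.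

2. Step 7. The oxetane opening may leak into an SN1 pathway and erode the configuration at C3, or the acid may trigger premature, unselective addition to the 1,1-disubstituted alkene. The fallback reverses the order of the two C–O bond formations with known reactions and sets out from 12. Mukaiyama–Isayama hydroperoxysilylation (Co(thd)2 cat., O2, Et3SiH, ClCH2CH2Cl, rt) should act preferentially at the more easily reduced 1,1-disubstituted alkene. It would give (2R)-2-methyl-2-[(2R)-2-methyl-2-[(triethylsilyl)peroxy]dodec-11-en-1-yl]oxetane F4 and its side-chain epimer (2R)-2-methyl-2-[(2S)-2-methyl-2-[(triethylsilyl)peroxy]dodec-11-en-1-yl]oxetane F5. Desilylation (TBAF, AcOH, THF, 0 °C) would give (2R)-2-[(2R)-2-hydroperoxy-2-methyldodec-11-en-1-yl]-2-methyloxetane F6 and (2R)-2-[(2S)-2-hydroperoxy-2-methyldodec-11-en-1-yl]-2-methyloxetane F7. Catalytic TMSOTf (CH2Cl2, −78 °C) should then bring about intramolecular 5-exo opening of the oxetane by the hydroperoxide with inversion at C3. This would give 16 and 2-[(3S,5S)-5-(dec-9-en-1-yl)-3,5-dimethyl-1,2-dioxolan-3-yl]ethan-1-ol F8, separated by chromatography. The fallback comes back to the route at 16, so steps 7–10 are not needed.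

3. Step 16. E selectivity at the new C9=C10 bond may be incomplete, and collapse of the β-oxido phosphonate may be slow. The fallback replaces kinetic E control by thermodynamic equilibration and sets out from 23 and 20. Bromide 23 and PPh3 (toluene, rt) would give [(2E,4E)-hepta-2,4-dien-1-yl](triphenyl)phosphonium bromide F9. Its ylide (NaHMDS, THF, −78 °C) and the carboxylate of 20 would give the triene as a mixture of 25 and 2-[(3R,5R)-5-[(9Z,11E,13E)-hexadeca-9,11,13-trien-1-yl]-3,5-dimethyl-1,2-dioxolan-3-yl]acetic acid F10. Iodine-catalysed isomerisation (I2, 2–5 mol %, CH2Cl2, ambient light) should then take the mixture to the all-E isomer. The fallback comes back to the route at 25.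

**Further compounds**

F1 | step 9 | 2-[(3S,5R)-5-[(acetyloxymercurio)methyl]-5-(dec-9-en-1-yl)-3-methyl-1,2-dioxolan-3-yl]ethyl acetate | C=CCCCCCCCC[C@]1(C[Hg]OC(C)=O)C[C@](C)(CCOC(C)=O)OO1
F2 | step 9 | 2-[(3S,5S)-5-[(acetyloxymercurio)methyl]-5-(dec-9-en-1-yl)-3-methyl-1,2-dioxolan-3-yl]ethyl acetate | C=CCCCCCCCC[C@@]1(C[Hg]OC(C)=O)C[C@](C)(CCOC(C)=O)OO1
F3 | step 9 | 2-[(3S,5S)-5-(dec-9-en-1-yl)-3,5-dimethyl-1,2-dioxolan-3-yl]ethyl acetate | C=CCCCCCCCC[C@@]1(C)C[C@](C)(CCOC(C)=O)OO1
F4 | step 7 | (2R)-2-methyl-2-[(2R)-2-methyl-2-[(triethylsilyl)peroxy]dodec-11-en-1-yl]oxetane | C=CCCCCCCCC[C@@](C)(OO[Si](CC)(CC)CC)C[C@@]1(C)CCO1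
F5 | step 7 | (2R)-2-methyl-2-[(2S)-2-methyl-2-[(triethylsilyl)peroxy]dodec-11-en-1-yl]oxetane | C=CCCCCCCCC[C@](C)(OO[Si](CC)(CC)CC)C[C@@]1(C)CCO1
F6 | step 7 | (2R)-2-[(2R)-2-hydroperoxy-2-methyldodec-11-en-1-yl]-2-methyloxetane | C=CCCCCCCCC[C@@](C)(OO)C[C@@]1(C)CCO1
F7 | step 7 | (2R)-2-[(2S)-2-hydroperoxy-2-methyldodec-11-en-1-yl]-2-methyloxetane | C=CCCCCCCCC[C@](C)(OO)C[C@@]1(C)CCO1
F8 | step 7 | 2-[(3S,5S)-5-(dec-9-en-1-yl)-3,5-dimethyl-1,2-dioxolan-3-yl]ethan-1-ol | C=CCCCCCCCC[C@@]1(C)C[C@](C)(CCO)OO1
F9 | step 16 | [(2E,4E)-hepta-2,4-dien-1-yl](triphenyl)phosphonium bromide | CC/C=C/C=C/C[P+](c1ccccc1)(c1ccccc1)c1ccccc1.[Br-]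
F10 | step 16 | 2-[(3R,5R)-5-[(9Z,11E,13E)-hexadeca-9,11,13-trien-1-yl]-3,5-dimethyl-1,2-dioxolan-3-yl]acetic acid | CC/C=C/C=C/C=C\CCCCCCCC[C@]1(C)C[C@](C)(CC(=O)O)OO1
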